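**Assumption:** the target SMILES has no stereocentre (the molecule is achiral), so "single enantiomer" needs no stereocontrol and the route simply makes this one compound.

**Retrosynthetic overview**
1. Cut the aryl–C(=O) bond of the acylphloroglucinol: phloroglucinol plus 11-(2-hydroxyphenyl)undecanenitrile (Hoesch acylation, then ketimine hydrolysis).
2. Cut the ArCH2–CH2 (sp2–sp3) bond of that nitrile: 2-iodophenol plus undec-10-enenitrile (9-BBN hydroboration, then B-alkyl Suzuki–Miyaura coupling).
3. No ring is formed; both benzene rings are bought intact. No protecting groups and no stereocentres.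

**Route**

Step 1
Reactants: 1 undec-10-enenitrile; 2 2-iodophenol
Product: 4 11-(2-hydroxyphenyl)undecanenitrile, via alkylborane 3 (not isolated)
Conditions: 1 (1.2 equiv), 9-BBN-H (0.5 M in THF, 1.25 equiv), 0 °C to rt, 4 h; then 2 (1.0 equiv), PdCl2(dppf)·CH2Cl2 (3 mol %), 3 M aq K3PO4 (3 equiv), DMF, 60 °C, 12 h; dilute HCl work-up, no peroxide (protects the nitrile)
Reagents that add atoms: none
Why: Anti-Markovnikov hydroboration of the terminal alkene with 9-BBN is much faster than attack on the nitrile, and the resulting primary B-alkyl-9-BBN undergoes B-alkyl Suzuki–Miyaura coupling with the aryl iodide (free phenol carried as its phenoxide) to form the ArCH2–CH2 bond; no stereocentre is created.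

Step 2
Reactants: 4 11-(2-hydroxyphenyl)undecanenitrile; 5 phloroglucinol (anhydrous)
Product: 7 11-(2-hydroxyphenyl)-1-(2,4,6-trihydroxyphenyl)undecan-1-one, via ketiminium chloride 6 (not isolated)
Conditions: 5 (1.5 equiv), fused ZnCl2 (0.5 equiv), dry HCl gas (saturation), dry Et2O, 0 °C then 4 °C, 48 h; decant ether from the separated iminium salt; H2O, reflux, 2 h
Reagents that add atoms: water, O
Why: In this Hoesch (Houben–Hoesch) reaction the HCl-activated nitrile is attacked at carbon only by the highly nucleophilic, C3-symmetric phloroglucinol (single regioisomer, and the iminium deactivates the ring against a second acylation), the far less reactive o-alkylphenol ring is left alone, and hot water hydrolyses the ketiminium salt to the ketone; no stereocentre is involved.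

**Compound list**
1 | undec-10-enenitrile | C=CCCCCCCCCC#N | starting material
2 | 2-iodophenol | Oc1ccccc1I | starting material
3 | 9-(10-cyanodecyl)-9-borabicyclo[3.3.1]nonane | N#CCCCCCCCCCCB1C2CCCC1CCC2 | intermediate
4 | 11-(2-hydroxyphenyl)undecanenitrile | N#CCCCCCCCCCCc1ccccc1O | intermediate
5 | phloroglucinol (benzene-1,3,5-triol) | Oc1cc(O)cc(O)c1 | starting material
6 | 11-(2-hydroxyphenyl)-1-(2,4,6-trihydroxyphenyl)undecan-1-iminium chloride | [NH2+]=C(CCCCCCCCCCc1ccccc1O)c1c(O)cc(O)cc1O.[Cl-] | intermediate
7 | 11-(2-hydroxyphenyl)-1-(2,4,6-trihydroxyphenyl)undecan-1-one (CNP0295227.0) | O=C(CCCCCCCCCCc1ccccc1O)c1c(O)cc(O)cc1O | target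

**Total step count:** 2
**Longest linear sequence:** 2 steps (1 → 4 → 7)

**Steps most likely to fail** (the route has only two steps, so both are ranked and there is no third)

1. Step 2 (Hoesch acylation). The long-chain nitrile may react sluggishly, and the free phenol of 4 may be diverted to an O-aryl imidate, giving low conversion or ester by-products after hydrolysis. Fallback: set out from 4 and hydrolyse the nitrile (KOH, ethylene glycol/H2O, 130 °C; then 2 M HCl) to 11-(2-hydroxyphenyl)undecanoic acid F3. Then carry out a direct Friedel–Crafts acylation of phloroglucinol 5 with this acid in neat BF3·OEt2 at 85 °C (aqueous NaOAc quench), the method used for phloretin-type dihydrochalcones from free phenolic acids. This comes back to the route at target 7.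

2. Step 1 (hydroboration / B-alkyl Suzuki coupling). The ortho-phenoxide of 2 may slow oxidative addition or bind to palladium or boron, so that protodeboronation and β-hydride elimination win. Fallback: set out from 2 and O-benzylate it (BnBr, K2CO3, acetone, reflux) to 1-(benzyloxy)-2-iodobenzene F1. Couple F1 with alkylborane 3 (made from 1 as before; PdCl2(dppf), aq K3PO4, DMF, 60 °C) to give 11-[2-(benzyloxy)phenyl]undecanenitrile F2. Remove the benzyl group by hydrogenolysis (H2 1 atm, 10 % Pd/C, EtOAc, rt; the aliphatic nitrile is inert under these conditions), which comes back to the route at 4.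

**Further compounds**
F1 | step 1 | 1-(benzyloxy)-2-iodobenzene | Ic1ccccc1OCc1ccccc1
F2 | step 1 | 11-[2-(benzyloxy)phenyl]undecanenitrile | N#CCCCCCCCCCCc1ccccc1OCc1ccccc1
F3 | step 2 | 11-(2-hydroxyphenyl)undecanoic acid | OC(=O)CCCCCCCCCCc1ccccc1O
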